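The plan rests on disconnecting C1'–C2' of the branch on C2, which turns the C2=C3 acid alkene (carboxyl and C1' on C2, C4 chain on C3) into a 2-methylene-3-hydroxy ester. The feature exploited is this acyclic 2-alkylidene array with C1 and C3' in a 1,5 relationship; no ring is involved, and the butenolide ring is attached later at C11–C12. In one operation an orthoester Claisen step bonds a two-carbon ester unit to the acrylate methylene and moves the alkene to C2=C3 with Z geometry. Its precursor is a Morita–Baylis–Hillman alcohol, a 2-(trimethylsilyl)ethyl ester with C11 as a silyl ether, grown from an (S)-4-isopropenyl δ-lactone that supplies C9.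

Key step: step 9

Remarks on the chemistry (one line each):
- Numbering follows the target: C1 is the CO2H carbon, the chain runs to C15 (the CH2 on the butenolide), and C1'–C4' is the branch on C2.
- C9 keeps one spatial arrangement from compound 3 onward; its descriptor reads S or R only because O, I or Zn on C11 raises the C10 arm above the C8 arm in the priority order.
- Assumption: (S)-BINAP delivers the (S)-lactone, by analogy with the face selection known for cyclic enones; the mirror-image ligand would be used if the sense proved opposite.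
- Compounds 6, 7, 9, 15 and 16 are epimer mixtures at the carbinol carbon; 15 is therefore written without a C3 descriptor, since both epimers converge in step 9.
- The C12 enoate partner is taken as the (E)-2-bromo enoate, which a known olefination type makes directly.
- Compounds 5, 19, 24 and 28 are taken as purchased reagents.

Step 1
Reactants: 1 5,6-dihydro-2H-pyran-2-one; 2 isopropenylboronic acid pinacol ester
Product: 3 (4S)-4-(prop-1-en-2-yl)oxan-2-one
Conditions: Rh(acac)(C2H4)2 (3 mol %), (S)-BINAP (3.3 mol %), 2 (2.5 equiv), dioxane/H2O 10:1, 100 °C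
Reagents that add atoms: none
Why: Rhodium-catalysed asymmetric 1,4-addition (Hayashi–Miyaura reaction): the isopropenyl–Rh/(S)-BINAP species should add to one face of the lactone alkene in the sense known for cyclic enones, which sets C9, the only stereocentre of the target, as the (S)-lactone centre.

Step 2
Reactants: 3 (S)-isopropenyl lactone
Product: 4 (4S)-4-(prop-1-en-2-yl)oxan-2-ol (lactol; anomer mixture)
Conditions: i-Bu2AlH (1.05 equiv), CH2Cl2, −78 °C; aq. KNaC4H4O6
Reagents that add atoms: none
Why: Partial reduction of a lactone by i-Bu2AlH at −78 °C should stop at the lactol because the aluminium hemiacetal does not collapse in the cold; the isopropenyl group and C9 are untouched.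

Step 3
Reactants: 4 lactol; 5 isopropenylmagnesium bromide
Product: 6 (5S)-2-methyl-5-(prop-1-en-2-yl)hept-1-ene-3,7-diol (C3 epimer mixture)
Conditions: 5 (3 equiv, 0.5 M in THF), THF, 0 °C → rt; H2O, aq. NH4Cl
Reagents that add atoms: none
Why: Grignard addition to the hydroxy aldehyde in equilibrium with the lactol (one equivalent of 5 is spent as base) should give the allylic diol; the new carbinol centre forms without control, which does not matter because step 5 removes it.

Step 4
Reactants: 6 allylic diol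
Product: 7 (5S)-7-{[tert-butyl(dimethyl)silyl]oxy}-2-methyl-5-(prop-1-en-2-yl)hept-1-en-3-ol (C3 epimer mixture)
Conditions: TBSCl (1.05 equiv), imidazole, CH2Cl2, −20 → 0 °C
Reagents that add atoms: tert-butyldimethylsilyl chloride, CC(C)(C)[Si](C)(C)Cl
Why: Silyl ether formation with TBSCl/imidazole should take place at the primary hydroxyl only, since the secondary allylic hydroxyl is much more hindered.

Step 5
Reactants: 7 mono-silylated allylic alcohol; 8 triethyl orthoacetate
Product: 10 ethyl (4E,7R)-9-{[tert-butyl(dimethyl)silyl]oxy}-4-methyl-7-(prop-1-en-2-yl)non-4-enoate, via ketene acetal 9 (not isolated)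
Conditions: 8 (6 equiv), EtCO2H (5 mol %), 140 °C, EtOH distilled off
Reagents that add atoms: none
Why: Johnson–Claisen rearrangement: ketene acetal 9 reacts through a chair with the C8 chain equatorial, which should give the E trisubstituted C6=C7 alkene and form C4–C5; the carbinol centre is erased and C9 is a spectator.

Step 6
Reactants: 10 ethyl ester
Product: 11 (4E,7R)-9-{[tert-butyl(dimethyl)silyl]oxy}-4-methyl-7-(prop-1-en-2-yl)non-4-enal
Conditions: i-Bu2AlH (1.05 equiv), CH2Cl2, −78 °C; MeOH, aq. KNaC4H4O6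
Reagents that add atoms: none
Why: Partial reduction of the ethyl ester with one equivalent of i-Bu2AlH at −78 °C should stop at the aldehyde through the stable tetrahedral aluminate; the silyl ether and the alkenes are inert.

Step 7
Reactants: 12 2-(trimethylsilyl)ethanol; 13 acryloyl chloride
Product: 14 2-(trimethylsilyl)ethyl prop-2-enoate
Conditions: Et3N, CH2Cl2, 0 °C
Reagents that add atoms: none
Why: Acylation of a primary alcohol by an acid chloride with Et3N as HCl scavenger (esterification) should give the acrylate cleanly at 0 °C.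

Step 8
Reactants: 11 C3 aldehyde; 14 silylethyl acrylate
Product: 15 2-(trimethylsilyl)ethyl (6E,9R)-11-{[tert-butyl(dimethyl)silyl]oxy}-3-hydroxy-6-methyl-2-methylidene-9-(prop-1-en-2-yl)undec-6-enoate (both C3 epimers)
Conditions: 14 (4 equiv), DABCO (1 equiv), neat, rt, several days
Reagents that add atoms: none
Why: Morita–Baylis–Hillman reaction: DABCO adds to the acrylate, the ammonium enolate attacks the unhindered aldehyde and the amine is expelled; the C3 carbinol forms as both epimers, which is harmless because step 9 erases it.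

Step 9
Reactants: 15 Morita–Baylis–Hillman alcohol; 8 triethyl orthoacetate
Product: 17 2-(trimethylsilyl)ethyl (2Z,6E,9R)-11-{[tert-butyl(dimethyl)silyl]oxy}-2-(3-ethoxy-3-oxopropyl)-6-methyl-9-(prop-1-en-2-yl)undeca-2,6-dienoate, via ketene acetal 16 (not isolated)
Conditions: 8 (8 equiv), EtCO2H (10 mol %), 140 °C, EtOH distilled off
Reagents that add atoms: none
Why: Acid-catalysed exchange of the C3 hydroxyl into the orthoester and loss of ethanol give the mixed ketene acetal 16, which undergoes a concerted [3,3] shift through a chair: the C3–O bond breaks, the ketene acetal CH2 bonds to the acrylate methylene (C1'–C2') and the alkene moves to C2=C3. This is a Johnson–Claisen rearrangement of a Morita–Baylis–Hillman alcohol, a substrate class known to react with orthoacetates. No ring closes and no stereocentre is made; the C3 carbinol centre is erased, so both epimers of 15 converge, and C9 takes no part. The step needs Z geometry at C2=C3 (C4 chain cis to the ester): in the chair the C4 chain on the carbinol carbon should prefer the equatorial site to escape a 1,3-diaxial contact with the ethoxy group, which places it anti to the new C1'–C2' bond. The opposing A(1,2) contact with the C2 ester is eased because the ester can twist out of plane, the unsubstituted methylene terminus leaves the chair undistorted, and the shift is driven by formation of an ester carbonyl and a conjugated trisubstituted alkene.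

Step 10
Reactants: 17 (2Z)-diester
Product: 18 2-(trimethylsilyl)ethyl (2Z,6E,9R)-11-{[tert-butyl(dimethyl)silyl]oxy}-6-methyl-2-(3-oxopropyl)-9-(prop-1-en-2-yl)undeca-2,6-dienoate
Conditions: i-Bu2AlH (1.05 equiv), toluene, −78 °C; MeOH, aq. KNaC4H4O6
Reagents that add atoms: none
Why: Chemoselective partial reduction with i-Bu2AlH: the saturated, unhindered ethyl ester should be attacked ahead of the conjugated, α-branched silylethyl ester, and at −78 °C with one equivalent the aluminate should hold until work-up releases the aldehyde.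

Step 11
Reactants: 18 C3' aldehyde; 19 isopropyltriphenylphosphonium iodide
Product: 21 2-(trimethylsilyl)ethyl (2Z,6E,9R)-11-{[tert-butyl(dimethyl)silyl]oxy}-6-methyl-2-(4-methylpent-3-en-1-yl)-9-(prop-1-en-2-yl)undeca-2,6-dienoate, via isopropylidenetriphenylphosphorane 20 (not isolated)
Conditions: 19 (1.5 equiv), n-BuLi (1.4 equiv), THF, 0 °C; then 18, −78 °C → rt
Reagents that add atoms: none
Why: Wittig olefination with the non-stabilised isopropylidene ylide 20 should convert the aldehyde into the C3'=C4' alkene, which has no geometry to control; the hindered conjugated ester should not be attacked at low temperature.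

Step 12
Reactants: 21 silyl ether
Product: 22 2-(trimethylsilyl)ethyl (2Z,6E,9R)-11-hydroxy-6-methyl-2-(4-methylpent-3-en-1-yl)-9-(prop-1-en-2-yl)undeca-2,6-dienoate
Conditions: CSA (10 mol %), MeOH/CH2Cl2 1:1, 0 °C
Reagents that add atoms: none
Why: Acid-catalysed methanolysis should remove the primary silyl ether, while the 2-(trimethylsilyl)ethyl ester, which fluoride would cleave, is stable to catalytic acid at 0 °C.

Step 13
Reactants: 22 C11 alcohol
Product: 23 2-(trimethylsilyl)ethyl (2Z,6E,9R)-11-iodo-6-methyl-2-(4-methylpent-3-en-1-yl)-9-(prop-1-en-2-yl)undeca-2,6-dienoate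
Conditions: PPh3, imidazole, I2, CH2Cl2, 0 °C → rt
Reagents that add atoms: iodine, II
Why: Appel-type iodination (PPh3/I2/imidazole) should replace the primary hydroxyl by iodide through SN2 attack on the alkoxyphosphonium ion; C9 and the alkenes are not involved.

Step 14
Reactants: 24 methyl 2-[bis(2,2,2-trifluoroethoxy)phosphoryl]acetate
Product: 25 methyl 2-[bis(2,2,2-trifluoroethoxy)phosphoryl]-2,2-dibromoacetate
Conditions: NaH (2.2 equiv), THF, 0 °C; Br2 (2.2 equiv), −78 °C → rt
Reagents that add atoms: bromine, BrBr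
Why: Double α-bromination of the phosphonoacetate through its sodium enolate: the monobromide is more acidic than 24 and is brominated again, so two equivalents of base and Br2 should lead cleanly to the dibromide.

Step 15
Reactants: 25 dibromophosphonate
Product: 26 methyl 2-[bis(2,2,2-trifluoroethoxy)phosphoryl]-2-bromoacetate (racemic)
Conditions: SnCl2·2H2O (1.0 equiv), EtOH/H2O, 0 °C
Reagents that add atoms: none
Why: Halophilic reduction by divalent tin (SnCl2) should remove one bromine from the gem-dibromide, the stabilised carbanion being protonated by the medium, which avoids the mixtures that direct monobromination tends to give.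

Step 16
Reactants: 27 4-bromofuran-2(5H)-one; 28 [2-(1,3-dioxolan-2-yl)ethyl]zinc bromide
Product: 29 4-[2-(1,3-dioxolan-2-yl)ethyl]furan-2(5H)-one
Conditions: 28 (1.3 equiv, 0.5 M in THF), Pd(PPh3)4 (5 mol %), THF, rt → 50 °C
Reagents that add atoms: none
Why: Negishi cross-coupling: oxidative addition into the activated C–Br bond of the bromobutenolide, transmetalation from zinc and reductive elimination should form the C15–ring bond under base-free conditions that spare the lactone.

Step 17
Reactants: 29 dioxolane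
Product: 30 3-(5-oxo-2,5-dihydrofuran-3-yl)propanal
Conditions: 2 M HCl (aq.)/THF 1:1, rt
Reagents that add atoms: water, O
Why: Acid-catalysed acetal hydrolysis should release the aldehyde, and the butenolide is stable to dilute aqueous acid.

Step 18
Reactants: 30 butenolide aldehyde; 26 bromophosphonate
Product: 31 methyl (2E)-2-bromo-5-(5-oxo-2,5-dihydrofuran-3-yl)pent-2-enoate
Conditions: 26 (1.2 equiv), t-BuOK (1.15 equiv), 18-crown-6, THF, −78 °C; then 30
Reagents that add atoms: none
Why: Horner–Wadsworth–Emmons olefination with a bis(trifluoroethyl) α-bromophosphonate (Still–Gennari-type kinetic control) should give the α-bromo enoate with the ester cis to the C14 chain, i.e. the 2E isomer; the weakly basic phosphonate anion at −78 °C should leave the butenolide alone.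

Step 19
Reactants: 23 C11 iodide; 31 (E)-2-bromo enoate
Product: 33 2-(trimethylsilyl)ethyl (2Z,6E,9S,12Z)-12-(methoxycarbonyl)-6-methyl-2-(4-methylpent-3-en-1-yl)-15-(5-oxo-2,5-dihydrofuran-3-yl)-9-(prop-1-en-2-yl)pentadeca-2,6,12-trienoate, via alkylzinc iodide 32 (not isolated)
Conditions: Zn dust (activated with BrCH2CH2Br and Me3SiCl), DMF, rt → 35 °C; then 31, PdCl2(dppf) (5 mol %), THF/DMF, rt → 40 °C
Reagents that add atoms: none
Why: Zinc insertion into the primary C–I bond followed by Negishi cross-coupling with the vinyl bromide, which proceeds with retention of alkene geometry, should form C11–C12 and deliver the Z C12=C13 enoate; esters and the butenolide tolerate the alkylzinc.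

Step 20
Reactants: 33 silylethyl ester
Product: 34 (2Z,6E,9S,12Z)-12-(methoxycarbonyl)-6-methyl-2-(4-methylpent-3-en-1-yl)-15-(5-oxo-2,5-dihydrofuran-3-yl)-9-(prop-1-en-2-yl)pentadeca-2,6,12-trienoic acid
Conditions: (Me2N)3S+ Me3SiF2− (TASF, 2.5 equiv), DMF, 0 °C → rt; aq. HCl to pH 3
Reagents that add atoms: none
Why: Fluoride attack on silicon triggers β-elimination of the 2-(trimethylsilyl)ethyl ester (ester deprotection), releasing ethene and Me3SiF, while the methyl ester and the butenolide should not react with the anhydrous fluoride source at 0 °C.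

Compound list
1 | 5,6-dihydro-2H-pyran-2-one | O=C1C=CCCO1 | starting material
2 | isopropenylboronic acid pinacol ester | CC(=C)B1OC(C)(C)C(C)(C)O1 | starting material
3 | (4S)-4-(prop-1-en-2-yl)oxan-2-one | C=C(C)[C@H]1CCOC(=O)C1 | intermediate
4 | (4S)-4-(prop-1-en-2-yl)oxan-2-ol (anomer mixture) | C=C(C)[C@H]1CCOC(O)C1 | intermediate
5 | isopropenylmagnesium bromide | C=C(C)[Mg]Br | starting material
6 | (5S)-2-methyl-5-(prop-1-en-2-yl)hept-1-ene-3,7-diol (C3 epimer mixture) | C=C(C)[C@H](CC(O)C(C)=C)CCO | intermediate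
7 | (5S)-7-{[tert-butyl(dimethyl)silyl]oxy}-2-methyl-5-(prop-1-en-2-yl)hept-1-en-3-ol (C3 epimer mixture) | C=C(C)[C@H](CC(O)C(C)=C)CCO[Si](C)(C)C(C)(C)C | intermediate
8 | triethyl orthoacetate | CCOC(C)(OCC)OCC | starting material
9 | ketene acetal: 7 with its secondary hydroxyl as the 1-ethoxyethenyl ether | C=C(C)[C@H](CC(OC(=C)OCC)C(C)=C)CCO[Si](C)(C)C(C)(C)C | intermediate
10 | ethyl (4E,7R)-9-{[tert-butyl(dimethyl)silyl]oxy}-4-methyl-7-(prop-1-en-2-yl)non-4-enoate | C=C(C)[C@H](C/C=C(\C)CCC(=O)OCC)CCO[Si](C)(C)C(C)(C)C | intermediate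
11 | (4E,7R)-9-{[tert-butyl(dimethyl)silyl]oxy}-4-methyl-7-(prop-1-en-2-yl)non-4-enal | C=C(C)[C@H](C/C=C(\C)CCC=O)CCO[Si](C)(C)C(C)(C)C | intermediate
12 | 2-(trimethylsilyl)ethanol | C[Si](C)(C)CCO | starting material
13 | acryloyl chloride | C=CC(=O)Cl | starting material
14 | 2-(trimethylsilyl)ethyl prop-2-enoate | C=CC(=O)OCC[Si](C)(C)C | intermediate
15 | 2-(trimethylsilyl)ethyl (6E,9R)-11-{[tert-butyl(dimethyl)silyl]oxy}-3-hydroxy-6-methyl-2-methylidene-9-(prop-1-en-2-yl)undec-6-enoate (both C3 epimers) | C=C(C)[C@H](C/C=C(\C)CCC(O)C(=C)C(=O)OCC[Si](C)(C)C)CCO[Si](C)(C)C(C)(C)C | intermediate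
16 | ketene acetal: 15 with its C3 hydroxyl as the 1-ethoxyethenyl ether | C=C(C)[C@H](C/C=C(\C)CCC(OC(=C)OCC)C(=C)C(=O)OCC[Si](C)(C)C)CCO[Si](C)(C)C(C)(C)C | intermediate
17 | 2-(trimethylsilyl)ethyl (2Z,6E,9R)-11-{[tert-butyl(dimethyl)silyl]oxy}-2-(3-ethoxy-3-oxopropyl)-6-methyl-9-(prop-1-en-2-yl)undeca-2,6-dienoate | C=C(C)[C@H](C/C=C(\C)CC/C=C(/CCC(=O)OCC)C(=O)OCC[Si](C)(C)C)CCO[Si](C)(C)C(C)(C)C | intermediate
18 | 2-(trimethylsilyl)ethyl (2Z,6E,9R)-11-{[tert-butyl(dimethyl)silyl]oxy}-6-methyl-2-(3-oxopropyl)-9-(prop-1-en-2-yl)undeca-2,6-dienoate | C=C(C)[C@H](C/C=C(\C)CC/C=C(/CCC=O)C(=O)OCC[Si](C)(C)C)CCO[Si](C)(C)C(C)(C)C | intermediate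
19 | isopropyltriphenylphosphonium iodide | CC(C)[P+](c1ccccc1)(c1ccccc1)c1ccccc1.[I-] | starting material
20 | isopropylidenetriphenylphosphorane | CC(C)=P(c1ccccc1)(c1ccccc1)c1ccccc1 | intermediate
21 | 2-(trimethylsilyl)ethyl (2Z,6E,9R)-11-{[tert-butyl(dimethyl)silyl]oxy}-6-methyl-2-(4-methylpent-3-en-1-yl)-9-(prop-1-en-2-yl)undeca-2,6-dienoate | C=C(C)[C@H](C/C=C(\C)CC/C=C(/CCC=C(C)C)C(=O)OCC[Si](C)(C)C)CCO[Si](C)(C)C(C)(C)C | intermediate
22 | 2-(trimethylsilyl)ethyl (2Z,6E,9R)-11-hydroxy-6-methyl-2-(4-methylpent-3-en-1-yl)-9-(prop-1-en-2-yl)undeca-2,6-dienoate | C=C(C)[C@H](C/C=C(\C)CC/C=C(/CCC=C(C)C)C(=O)OCC[Si](C)(C)C)CCO | intermediate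
23 | 2-(trimethylsilyl)ethyl (2Z,6E,9R)-11-iodo-6-methyl-2-(4-methylpent-3-en-1-yl)-9-(prop-1-en-2-yl)undeca-2,6-dienoate | C=C(C)[C@H](C/C=C(\C)CC/C=C(/CCC=C(C)C)C(=O)OCC[Si](C)(C)C)CCI | intermediate
24 | methyl 2-[bis(2,2,2-trifluoroethoxy)phosphoryl]acetate | COC(=O)CP(=O)(OCC(F)(F)F)OCC(F)(F)F | starting material
25 | methyl 2-[bis(2,2,2-trifluoroethoxy)phosphoryl]-2,2-dibromoacetate | COC(=O)C(Br)(Br)P(=O)(OCC(F)(F)F)OCC(F)(F)F | intermediate
26 | methyl 2-[bis(2,2,2-trifluoroethoxy)phosphoryl]-2-bromoacetate (racemic) | COC(=O)C(Br)P(=O)(OCC(F)(F)F)OCC(F)(F)F | intermediate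
27 | 4-bromofuran-2(5H)-one | O=C1OCC(Br)=C1 | starting material
28 | [2-(1,3-dioxolan-2-yl)ethyl]zinc bromide | Br[Zn]CCC1OCCO1 | starting material
29 | 4-[2-(1,3-dioxolan-2-yl)ethyl]furan-2(5H)-one | O=C1OCC(CCC2OCCO2)=C1 | intermediate
30 | 3-(5-oxo-2,5-dihydrofuran-3-yl)propanal | O=CCCC1=CC(=O)OC1 | intermediate
31 | methyl (2E)-2-bromo-5-(5-oxo-2,5-dihydrofuran-3-yl)pent-2-enoate | COC(=O)/C(Br)=C\CCC1=CC(=O)OC1 | intermediate
32 | alkylzinc iodide: 23 with ZnI in place of I on C11 (9R) | C=C(C)[C@H](C/C=C(\C)CC/C=C(/CCC=C(C)C)C(=O)OCC[Si](C)(C)C)CC[Zn]I | intermediate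
33 | 2-(trimethylsilyl)ethyl (2Z,6E,9S,12Z)-12-(methoxycarbonyl)-6-methyl-2-(4-methylpent-3-en-1-yl)-15-(5-oxo-2,5-dihydrofuran-3-yl)-9-(prop-1-en-2-yl)pentadeca-2,6,12-trienoate | C=C(C)[C@H](C/C=C(\C)CC/C=C(/CCC=C(C)C)C(=O)OCC[Si](C)(C)C)CC/C(=C/CCC1=CC(=O)OC1)C(=O)OC | intermediate
34 | (2Z,6E,9S,12Z)-12-(methoxycarbonyl)-6-methyl-2-(4-methylpent-3-en-1-yl)-15-(5-oxo-2,5-dihydrofuran-3-yl)-9-(prop-1-en-2-yl)pentadeca-2,6,12-trienoic acid (CNP0162600.1) | C=C(C)[C@H](C/C=C(\C)CC/C=C(/CCC=C(C)C)C(=O)O)CC/C(=C/CCC1=CC(=O)OC1)C(=O)OC | target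

Total step count: 20. Longest linear sequence: 14 steps (steps 1–6, 8–13, 19 and 20, from 1 to 34); step 7 and steps 14–18 are side branches.

Steps most likely to fail

1. Step 9 (key step). The A(1,2) contact between the equatorial C4 chain and the C2 ester may let the chair with an axial chain compete, so that Z/E control at C2=C3 erodes. Fallback, setting out from aldehyde 11 and returning at 21: olefination of 11 with 26 (t-BuOK, 18-crown-6, THF, −78 °C) should give methyl (2E,6E,9R)-2-bromo-11-{[tert-butyl(dimethyl)silyl]oxy}-6-methyl-9-(prop-1-en-2-yl)undeca-2,6-dienoate F1, whose geometry can be checked and purified at this stage. Negishi coupling of F1 with (4-methylpent-3-en-1-yl)zinc bromide F2 (from 5-bromo-2-methylpent-2-ene, Zn dust, catalytic I2, DMA, 70 °C; then PdCl2(dppf), THF) should replace bromine with retention and give methyl (2Z,6E,9R)-11-{[tert-butyl(dimethyl)silyl]oxy}-6-methyl-2-(4-methylpent-3-en-1-yl)-9-(prop-1-en-2-yl)undeca-2,6-dienoate F3. Saponification (LiOH, THF/MeOH/H2O, 50 °C) should give (2Z,6E,9R)-11-{[tert-butyl(dimethyl)silyl]oxy}-6-methyl-2-(4-methylpent-3-en-1-yl)-9-(prop-1-en-2-yl)undeca-2,6-dienoic acid F4, and esterification with 12 (EDC·HCl, DMAP, CH2Cl2) returns to 21. This bypasses steps 8–11.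

2. Step 10. Hydride may also be delivered to the conjugated silylethyl ester, or the aluminate may collapse early and the aldehyde be reduced further. Fallback, setting out from 17 and returning at 18: LiOH (1.1 equiv, THF/H2O, 0 °C) should hydrolyse only the unhindered ethyl ester to (4Z,8E,11R)-13-{[tert-butyl(dimethyl)silyl]oxy}-8-methyl-11-(prop-1-en-2-yl)-4-{[2-(trimethylsilyl)ethoxy]carbonyl}trideca-4,8-dienoic acid F5. Activation with isobutyl chloroformate and N-methylmorpholine (THF, −15 °C) gives the isobutyl carbonic mixed anhydride F6, which is reduced in the same flask with aqueous NaBH4 to 2-(trimethylsilyl)ethyl (2Z,6E,9R)-11-{[tert-butyl(dimethyl)silyl]oxy}-2-(3-hydroxypropyl)-6-methyl-9-(prop-1-en-2-yl)undeca-2,6-dienoate F7. F7 is oxidised at once, before it can lactonise, with Dess–Martin periodinane (NaHCO3, CH2Cl2, 0 °C) to 18.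

3. Step 19. During zinc insertion the C11 radical may close 5-exo onto C7, the alkylzinc may be protonated, or β-hydride elimination after transmetalation may outrun reductive elimination. Fallback, setting out from 23 and returning at 33: alkylation of the sodium salt of 24 (3 equiv, NaH, DMF, 0 → 50 °C) with 23 should give 2-(trimethylsilyl)ethyl (2Z,6E,9S)-12-[bis(2,2,2-trifluoroethoxy)phosphoryl]-13-methoxy-6-methyl-2-(4-methylpent-3-en-1-yl)-13-oxo-9-(prop-1-en-2-yl)trideca-2,6-dienoate F8 (C12 epimers). Still–Gennari olefination of F8 with aldehyde 30 (KN(SiMe3)2, 18-crown-6, THF, −78 °C) should then form the Z C12=C13 enoate and give 33.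

Further compounds
F1 | step 9 | methyl (2E,6E,9R)-2-bromo-11-{[tert-butyl(dimethyl)silyl]oxy}-6-methyl-9-(prop-1-en-2-yl)undeca-2,6-dienoate | C=C(C)[C@H](C/C=C(\C)CC/C=C(/Br)C(=O)OC)CCO[Si](C)(C)C(C)(C)C
F2 | step 9 | (4-methylpent-3-en-1-yl)zinc bromide | CC(C)=CCC[Zn]Br
F3 | step 9 | methyl (2Z,6E,9R)-11-{[tert-butyl(dimethyl)silyl]oxy}-6-methyl-2-(4-methylpent-3-en-1-yl)-9-(prop-1-en-2-yl)undeca-2,6-dienoate | C=C(C)[C@H](C/C=C(\C)CC/C=C(/CCC=C(C)C)C(=O)OC)CCO[Si](C)(C)C(C)(C)C
F4 | step 9 | (2Z,6E,9R)-11-{[tert-butyl(dimethyl)silyl]oxy}-6-methyl-2-(4-methylpent-3-en-1-yl)-9-(prop-1-en-2-yl)undeca-2,6-dienoic acid | C=C(C)[C@H](C/C=C(\C)CC/C=C(/CCC=C(C)C)C(=O)O)CCO[Si](C)(C)C(C)(C)C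
F5 | step 10 | (4Z,8E,11R)-13-{[tert-butyl(dimethyl)silyl]oxy}-8-methyl-11-(prop-1-en-2-yl)-4-{[2-(trimethylsilyl)ethoxy]carbonyl}trideca-4,8-dienoic acid | C=C(C)[C@H](C/C=C(\C)CC/C=C(/CCC(=O)O)C(=O)OCC[Si](C)(C)C)CCO[Si](C)(C)C(C)(C)C
F6 | step 10 | isobutyl carbonic mixed anhydride of F5 | C=C(C)[C@H](C/C=C(\C)CC/C=C(/CCC(=O)OC(=O)OCC(C)C)C(=O)OCC[Si](C)(C)C)CCO[Si](C)(C)C(C)(C)C
F7 | step 10 | 2-(trimethylsilyl)ethyl (2Z,6E,9R)-11-{[tert-butyl(dimethyl)silyl]oxy}-2-(3-hydroxypropyl)-6-methyl-9-(prop-1-en-2-yl)undeca-2,6-dienoate | C=C(C)[C@H](C/C=C(\C)CC/C=C(/CCCO)C(=O)OCC[Si](C)(C)C)CCO[Si](C)(C)C(C)(C)C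
F8 | step 19 | 2-(trimethylsilyl)ethyl (2Z,6E,9S)-12-[bis(2,2,2-trifluoroethoxy)phosphoryl]-13-methoxy-6-methyl-2-(4-methylpent-3-en-1-yl)-13-oxo-9-(prop-1-en-2-yl)trideca-2,6-dienoate (C12 epimers) | C=C(C)[C@H](C/C=C(\C)CC/C=C(/CCC=C(C)C)C(=O)OCC[Si](C)(C)C)CCC(C(=O)OC)P(=O)(OCC(F)(F)F)OCC(F)(F)F
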